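The data are simulated with constants of no real substance, noise included.

If I wanted the end of the east flask, I had to follow one molecule of E through its forks, since each E that went to Z took one L with it.

| flask | G | L | E | J | remark | time |
|---|---|---|---|---|---|---|
| east | 0.68 M | 0.748 M | 0.34 M | 0.068 M | the very flask that is asked about, followed so far |  |
| north-west | 1 M | 0.748 M | 0.34 M | 0.068 M | run made earlier |  |
| flask | 0.68 M | 0.748 M | 0.340 M | 0.0680 M |  | 5.0 h |

- east (time / min: G / %, Q / %): 20.0: 62.0, 29.2; 40.0: 55.2, 36.5; 50.0: 53.5, 38.0; 80.0: 49.3, 41.1; 90.0: 49.9, 40.2
- north-west (time / h: G / %, Q / %): 0.667: 57.8, 33.8; 1.33: 55.2, 36.1; 2.00: 54.9, 36.7; 3.00: 55.1, 36.7; 4.00: 55.0, 36.2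

(each reading ± 0.5 percentage points)

- steps that have been proposed: G + L <-> Q; E + L -> Z; G + E -> X; E + J -> D
- the reaction counts as stopped when no species that holds the G changes by six tenths of a point or more over the second half of the time

* at 5.0 h, what has stopped the reaction, if anything has (it is still moving / L has run out first / all of G has reacted / forward and back rates have come level)
* share of the G used up at 5.0 h
* Q at 5.0 h, in percent of the G charged

1. The first instants. I counted the gap below the whole charge in G plus Q as X. In the north-west run it stood at 8.40% at 0.667 h. Over the last three readings Q averaged 36.5% and G averaged 55.0%, so the gap averaged 8.47%. So the gap had stopped growing by the first reading, within the scatter.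

2. The middle. I sorted the E of that run by its forks. The gap gave X 24.9% of it. I let D take the whole charge of J, an upper limit, which was 20.0% of E. I gave Z the rest, 55.1%.

3. The end. Z then used 25.0% of the L charge and Q used 48.8%, so 26.1% remained. The run was flat with L still there, so I read the plateau as an equilibrium. I named the tilt 2.54: Q over G, divided by the fraction of L left. It is the equilibrium constant in units of the L charge, and I held it for flasks with this L charge.

4. The east flask. Its last two readings gave X 9.75%. Before Q, the same count left 72.5% of L. Solving the tilt for Q gave me 42.0%, a little above the forecast's 41.5%. The forecast gave 50.9% used up and said “So the plateau is G + L <-> Q equilibrium”: forward and back rates have come level.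

5. The outcome in the flask at 5.0 h: forward and back rates have come level, with 51.1% of G used up and Q at 41.7%.

    G + L ⇌ Q (K = 3.40 /M, k = 0.0460 /M/min)
    E + L → Z (k = 0.210 /M/min)
    G + E → X (k = 0.0610 /M/min)
    E + J → D (k = 1.40 /M/min)

6. Over the second half of the time the largest change was 0.06 percentage points. With 34% of L left, the tilt asked for Q over G of 0.854, and this flask stood at 0.853. In the neighbour charged with 0.20 M of E, 40% of L was left, so the tilt asked for 1.03. That neighbour held Q 48.2% over G 46.9%, a ratio of 1.03.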